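| flask | starting material | partner | product | time |
|---|---|---|---|---|
| winter | 0.300 M | 0.330 M |  |  |
| dusk | 0.150 M | 0.180 M |  |  |
| summer | 0.450 M | 0.330 M |  |  |
| noon | 0.300 M | 0.330 M | 0.0900 M |  |
| autumn | 0.300 M | 1.70 M |  | 6.1 min |

| run | time / min | [product] / M |
|---|---|---|
| winter run | 0.24 | 0.0297 |
| winter run | 0.39 | 0.0445 |
| winter run | 0.61 | 0.0559 |
| winter run | 0.97 | 0.0781 |
| winter run | 1.5 | 0.1021 |
| winter run | 2.4 | 0.1185 |
| winter run | 3.9 | 0.1319 |
| winter run | 6.1 | 0.1373 |
| dusk run | 0.24 | 0.0084 |
| dusk run | 0.39 | 0.0111 |
| dusk run | 0.61 | 0.0178 |
| dusk run | 0.97 | 0.0248 |
| dusk run | 1.5 | 0.0313 |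
| dusk run | 2.4 | 0.0429 |
| dusk run | 3.9 | 0.0470 |
| dusk run | 6.1 | 0.0486 |
| summer run | 0.24 | 0.0448 |
| summer run | 0.39 | 0.0592 |
| summer run | 0.61 | 0.0838 |
| summer run | 0.97 | 0.1113 |
| summer run | 1.5 | 0.1346 |
| summer run | 2.4 | 0.1572 |
| summer run | 3.9 | 0.1735 |
| summer run | 6.1 | 0.1855 |
| noon run | 0.24 | 0.1193 |
| noon run | 0.39 | 0.1336 |
| noon run | 0.61 | 0.1476 |
| noon run | 0.97 | 0.1679 |
| noon run | 1.5 | 0.1876 |
| noon run | 2.4 | 0.2088 |
| noon run | 3.9 | 0.2197 |
| noon run | 6.1 | 0.2270 |

(readings scatter by 0.002 M)

* reaction order in [partner] at the outset, round the charge of the winter run, defined at two percent of the starting material turned into product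
* reaction order in [starting material] at the outset, round the charge of the winter run, defined at two percent of the starting material turned into product (one fixed amount of product, the same in the runs compared)
* product in the autumn run at 6.1 min, as a share of the starting material charged

- Overall: starting material + partner -> product.
- Constant volume, constant temperature.
- An order is taken over about fifteen percent of the charge, up and down.

After 6.1 min at the one temperature, the winter run had made 0.1373 M of product. Counted by product, that spared 0.163 M of starting material and 0.193 M of partner. The first winter reading gave a rate constant of 1.25 /M/min, so those amounts, near enough for the last stretch, should have made product at 0.0392 M/min. The last two winter readings showed 0.00245 M/min, which is slower. So something faded besides plain consumption. I spread that gap over the time and read a fade constant of 0.554 /min, a fade time of 1.80 min.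

The autumn run charged 5.67 times as much partner as starting material, so I treated it as pseudo-first-order. I defined the capture time, the reciprocal of the rate constant times the charged [partner], as 0.471 min. With [partner] held at its charge, and with the starting material used up against a first-order loss, the product share is the loss time over the sum of loss time and capture time. With the whole fade placed on the starting material, I reckoned 79.3 %. I held that as a low estimate.

The forecast gave an order of 1 in [partner] and 1 in [starting material] round the winter charge, and 97 % for the autumn run, “assuming the high partner level doesn't alter the decay”. I turned that round. For this share, the loss time of starting material had to reach 15.2 min, which is 8.44 times my fade time. The question was where the fade sat.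

Round the winter charge, the order came out at 1.0 in [partner] and 1.0 in [starting material], and the autumn run gave 88.8 % of its charged starting material as product at 6.1 min.

    starting material + partner → product (1.338 /M/min)
    starting material → decomposed substrate (0.2388 /min)
    partner → lost reagent (0.1794 /min)

The loss of starting material to decomposed substrate accounted for 99 % of what was missing. With that step taken away, the autumn run reached 99.9 %. The loss time of starting material was 4.19 min, shorter than the 15.2 min required. Set against my capture time for the autumn run, it gave a share of 89.9 %. The autumn run without the loss of partner to lost reagent gave 89.7 %.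

(The numbers in the tables are simulated for an exercise.)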